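**Assumption:** the target has no stereocentre (it is achiral), so no stereocontrol is needed; the SMILES shows the free hydrogen sulfate, so the product is delivered as the free acid, liberated from its ammonium salt.

## Retrosynthetic overview

1. No C–C bond is made: rings A and B and the three-carbon bridge are bought together in hesperetin dihydrochalcone 1, a commercial bulk flavouring ingredient.
2. Key disconnection: O1–C2 of the pyranone. Ring C is the only ring formed, closed by an aerobic dehydrogenative oxa-cyclisation of 1 to flavone 4 through chalcone 2 and flavanone 3.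
3. Last disconnection: O7–S. Site-selective sulfation of 4 gives salt 5, and H+ exchange gives target 6.

## Route

**Step 1**
Reactants: 1 hesperetin dihydrochalcone
Product: 4 diosmetin, via E-hesperetin chalcone 2 (not isolated), via racemic hesperetin 3 (not isolated)
Conditions: Pd(TFA)2 (10 mol%), 4,5-diazafluoren-9-one (10 mol%), TFA (0.5 equiv), O2 (1 atm), DMSO, 100 °C, 24 h; pour into dilute aq. HCl, filter
Reagents that add atoms: none
Why: Proposed new method: a Pd(II)-catalysed aerobic double dehydrogenation with an interposed 6-endo oxa-Michael ring closure, run on a fully unprotected tetrahydroxy dihydrochalcone — Pd(II) forms a C-bound enolate at the α-CH2 and β-hydride elimination gives E-chalcone 2, one of the two equivalent ortho OH groups adds to the enone to make the O1–C2 bond of flavanone 3 (2',6'-dihydroxychalcones close spontaneously), a second Pd-enolate/β-hydride elimination gives flavone 4, and O2 reoxidises Pd(0) to give only water; the closest known reaction type is the Pd(TFA)2/DMSO/O2 α,β-dehydrogenation of ketones and the Pd(II) oxidative cyclisation of simple or O-protected 2'-hydroxydihydrochalcones, here extended to a free phloroglucinol-type ring A and a free ring-B phenol (TFA keeps the phenols protonated so they neither bind nor reduce Pd), and the transient C2 stereocentre of 3 is racemic and is erased.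

**Step 2**
Reactants: 4 diosmetin
Product: 6 luteolin 4'-methyl ether 7-sulfate (target), via triethylammonium diosmetin 7-sulfate 5 (not isolated)
Conditions: Me3N·SO3 (1.5 equiv), Et3N (1.1 equiv), DMF, 40 °C, 6 h; dilute with cold water, wash with EtOAc; Dowex 50WX8 (H+ form), 0–5 °C; freeze-dry
Reagents that add atoms: sulfur trioxide trimethylamine complex, C[N+](C)(C)S(=O)(=O)[O-]
Why: Site-selective O-sulfation of a phenoxide with an amine–SO3 complex: the 7-OH (vinylogous carboxylic acid, pKa about 7) is ionised by one equivalent of Et3N far ahead of the 3'-OH (pKa about 10) and the chelated 5-OH, so SO3 is transferred to O7, and cold H+ exchange of salt 5 followed by immediate freeze-drying frees the hydrogen sulfate without hydrolysing the aryl sulfate or touching the methyl ether.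

## Compound list

1 | hesperetin dihydrochalcone, 3-(3-hydroxy-4-methoxyphenyl)-1-(2,4,6-trihydroxyphenyl)propan-1-one | COc1ccc(CCC(=O)c2c(O)cc(O)cc2O)cc1O | starting material
2 | E-hesperetin chalcone, (E)-3-(3-hydroxy-4-methoxyphenyl)-1-(2,4,6-trihydroxyphenyl)prop-2-en-1-one | COc1ccc(/C=C/C(=O)c2c(O)cc(O)cc2O)cc1O | intermediate
3 | racemic hesperetin, 5,7-dihydroxy-2-(3-hydroxy-4-methoxyphenyl)chroman-4-one (racemate, stereocentre not controlled) | COc1ccc(C2CC(=O)c3c(O)cc(O)cc3O2)cc1O | intermediate
4 | diosmetin, 5,7-dihydroxy-2-(3-hydroxy-4-methoxyphenyl)-4H-chromen-4-one | COc1ccc(-c2cc(=O)c3c(O)cc(O)cc3o2)cc1O | intermediate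
5 | triethylammonium diosmetin 7-sulfate | COc1ccc(-c2cc(=O)c3c(O)cc(OS(=O)(=O)[O-])cc3o2)cc1O.CC[NH+](CC)CC | intermediate
6 | luteolin 4'-methyl ether 7-sulfate, 5-hydroxy-2-(3-hydroxy-4-methoxyphenyl)-4-oxo-4H-chromen-7-yl hydrogen sulfate | COc1ccc(-c2cc(=O)c3c(O)cc(OS(=O)(=O)O)cc3o2)cc1O | target

## Step count and risks

Total step count: 2. Longest linear sequence: 2.

The route has only two steps, so both are ranked; a third does not exist.

**Most likely to fail: step 1 (the proposed new method).** The polyphenol may deactivate Pd, or the cascade may stall at flavanone 3, whose chelated carbonyl enolises slowly. The fallback uses known chemistry and sets out from 3, racemic hesperetin, either isolated from a stalled run or simply bought, since it is a cheap commercial citrus flavanone. It is dehydrogenated with I2 (1.1 equiv) in pyridine at 95 °C, the classical iodine/pyridine flavanone-to-flavone dehydrogenation (C3 iodination, then elimination), which tolerates the free 5-, 7- and 3'-OH groups. It comes back to the route at 4. It makes no new compound (F0).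

**Second: step 2.** Sulfation may occur at O3' beside O7, or twice, and the sulfate may be lost during acid liberation. The fallback sets out from 4 and fixes the site by protection instead of by acidity. Peracetylation (Ac2O, pyridine, cat. DMAP, 60 °C) gives diosmetin 5,7,3'-tri-O-acetate F1. The 7-O-acetyl group, the most activated ester, is removed selectively with PhSH and imidazole in NMP at 0 °C to rt to give 5,3'-di-O-acetyldiosmetin F2, whose only free OH is O7. Sulfation (Me3N·SO3, Et3N, DMF, 40 °C) gives triethylammonium 5,3'-di-O-acetyldiosmetin 7-sulfate F3. Methanolysis of both aryl acetates (Et3N, MeOH/H2O, rt; the sulfate monoester anion is inert to base) comes back to the route at 5, which is taken on to 6 by the H+ exchange of step 2.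

## Further compounds

F0 | step 1 | none | none
F1 | step 2 | diosmetin 5,7,3'-tri-O-acetate | COc1ccc(-c2cc(=O)c3c(OC(C)=O)cc(OC(C)=O)cc3o2)cc1OC(C)=O
F2 | step 2 | 5,3'-di-O-acetyldiosmetin | COc1ccc(-c2cc(=O)c3c(OC(C)=O)cc(O)cc3o2)cc1OC(C)=O
F3 | step 2 | triethylammonium 5,3'-di-O-acetyldiosmetin 7-sulfate | COc1ccc(-c2cc(=O)c3c(OC(C)=O)cc(OS(=O)(=O)[O-])cc3o2)cc1OC(C)=O.CC[NH+](CC)CC
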